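**One step.** A one-way, one-step world relaxes with a single time constant toward an end value, and that end value is the whole charge. Here each exchange frees G, and G destroys Q, so I asked first what the end state must be.

all flasks: Q 0.41 M

| run | X | remark | time |
|---|---|---|---|
| birch | 0.43 equiv | run made earlier |  |
| oak | 2.9 equiv | run made earlier |  |
| teal | 0.800 equiv |  | 8.0 d |
| violet | 3.00 equiv |  | 8.0 d |
| green | 4.00 equiv |  | 8.0 d |

| run | time / d | L / % |
|---|---|---|
| birch | 0.333 | 0 |
| birch | 0.625 | 1.8 |
| birch | 1.04 | 0 |
| birch | 2.00 | 4.1 |
| birch | 4.00 | 5.4 |
| oak | 0.333 | 8.4 |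
| oak | 0.625 | 19.1 |
| oak | 1.04 | 28.1 |
| oak | 2.00 | 39.4 |
| oak | 4.00 | 41.1 |

(readings scatter by 1 percentage point)

- amount of L at the end, in percent of the Q charged, for each flask in turn (teal, violet, green)

**The ledger.** I kept the books on Q, which I took as the limiting reagent, in fractions of its charge. Counted net of its way back, the first exchange moves a Q to Z, spending one X and freeing one G. Counted the same way, the second moves a Z to L, spending another X and freeing another G. Each G that meets a Q writes that Q off to E, with no X spent. When the Q entry closes, E, Z and L together make up the charge.

**Oak's reading.** In oak, L read 39.4% after 2.00 d and 41.1% after 4.00 d. Z was not read, so I assumed it had passed on to L, which gives 41.1%. This is the survivor share: the part of the charge that escapes E, counted as Z plus L. The other 58.9% I booked to E, as an estimate for oak.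

**The bill.** A survivor costs one X as Z and two as L, so turning them all into L costs 0.822 equiv. Teal brings 0.800 equiv. If teal saves the same share, its L stays under a ceiling of 38.9%, which is the charge of X less the survivors. That is my ceiling, not an estimate of the level. Violet and green bring 3.00 equiv and 4.00 equiv, so I put their L near the survivor share.

**The forecast.** It gave 25%, 42% and 46%, holding that “More X favours uptake only weakly”. Its teal figure lies below my ceiling, and its green figure above my share.

**The flask.** Teal, violet and green gave 21.6%, 42.8% and 46.0%.

    Q + X ⇌ G + Z (K = 2.40, k = 3.00 × 10⁻⁵ /M/s)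
    Z + X ⇌ G + L (K = 1.70, k = 1.20 × 10⁻⁵ /M/s)
    G + Q → E (k = 3.90 × 10⁻⁴ /M/s)

**Survivors counted.** In violet at 8.0 d, E held 53.0% and the survivors came to 46.9%. Taking away the loss of G + Q to E lifts violet's L from 42.8% to 56.8%, which is 24% of what L lacks of the whole charge. Teal's survivors came to 42.0%, beside the 41.1% from oak, yet its L stood at 21.6%, under the ceiling, with Z holding 20.4%. Green's survivors came to 49.7%.

(All runs stem from a simulated flask with made-up constants; noise was put on by code.)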